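**Retrosynthetic overview**
1. Target 22 ⇐ tris-benzyl ether 21 (hydrogenolysis) ⇐ cis-2,6-oxan-4-one 19 (equatorial hydride delivery and in situ acetylation set C4).
2. 19 ⇐ 3-arylcyclobutanone 17 + aldehyde 8: acid-catalysed, enantioselective two-atom ring expansion (C2–C3 heterolysis of the cyclobutanone, formal insertion of the aldehyde C=O), which sets C2 and C6.
3. 17 ⇐ aryl iodide 15 + 3-oxocyclobutane-1-carboxylic acid 16 (decarboxylative arylation); 8 ⇐ aryl iodide 6 + allyl alcohol 7 (Heck).
4. 15 ⇐ 13 ⇐ 10 ⇐ 9 and 6 ⇐ 4 ⇐ 1: ortho-lithiation/oxidation makes the phenol that then directs para-iodination, with O-benzylation in the same pot.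
5. Ring order: both arenes (ring A on the ethyl chain, ring B on C2) and the four-membered ring are bought intact; the oxane is the only ring made (step 8).

Assumption: 3-(benzyloxy)phenol and 3-oxocyclobutane-1-carboxylic acid are bought, benzyl is the only protecting group, and the antipode of the chiral acid in step 8 that gives the (2S,6S) ketone is fixed by a preliminary screen.

**Route**

Step 1
Reactants: 1 anisole
Product: 4 2-methoxyphenol, via (2-methoxyphenyl)lithium 2 (not isolated), via lithium trimethoxy(2-methoxyphenyl)borate 3 (not isolated)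
Conditions: n-BuLi, TMEDA, Et2O, 0 °C → rt; B(OMe)3, −78 °C → rt; AcOH, 30% aq. H2O2, 0 °C → rt
Reagents that add atoms: hydrogen peroxide OO; n-butyllithium [Li]CCCC and trimethyl borate COB(OC)OC (their atoms stay only in 2 and 3)
Why: Directed ortho-metalation by the methoxy group, then borylation and peroxide oxidation of the aryl borate, turns the ortho C–H into the phenol.

Step 2
Reactants: 4 2-methoxyphenol
Product: 6 1-(benzyloxy)-4-iodo-2-methoxybenzene, via 4-iodo-2-methoxyphenol 5 (not isolated)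
Conditions: I2 (1.0 equiv), K2CO3 (2.5 equiv), DMF, 0 °C → rt; then BnBr (1.2 equiv), 50 °C
Reagents that add atoms: iodine II; benzyl bromide BrCc1ccccc1
Why: Electrophilic aromatic iodination of the phenoxide goes para to the oxygen, and Williamson O-benzylation in the same pot fixes the ring A pattern (minor ortho-iodo isomer removed by crystallisation of 6).

Step 3
Reactants: 6 1-(benzyloxy)-4-iodo-2-methoxybenzene; 7 prop-2-en-1-ol (allyl alcohol)
Product: 8 3-[4-(benzyloxy)-3-methoxyphenyl]propanal
Conditions: 7 (1.5 equiv), Pd(OAc)2 (3 mol%), n-Bu4NCl, NaHCO3, DMF, 40 °C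
Reagents that add atoms: none
Why: Heck arylation of allyl alcohol under ligand-free phase-transfer conditions: the aryl–palladium species (from oxidative addition to zerovalent palladium) adds to the terminal carbon, and β-hydride elimination toward the carbinol gives the enol, which tautomerises to the saturated aldehyde.

Step 4
Reactants: 9 3-(benzyloxy)phenol
Product: 10 1-(benzyloxy)-3-methoxybenzene
Conditions: MeI, K2CO3, acetone, reflux
Reagents that add atoms: iodomethane CI
Why: Williamson O-methylation of the free phenol.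

Step 5
Reactants: 10 1-(benzyloxy)-3-methoxybenzene
Product: 13 2-(benzyloxy)-6-methoxyphenol, via [2-(benzyloxy)-6-methoxyphenyl]lithium 11 (not isolated), via lithium [2-(benzyloxy)-6-methoxyphenyl]trimethoxyborate 12 (not isolated)
Conditions: n-BuLi, THF, 0 °C → rt; B(OMe)3, −78 °C → rt; AcOH, 30% aq. H2O2, 0 °C → rt
Reagents that add atoms: hydrogen peroxide OO; n-butyllithium [Li]CCCC and trimethyl borate COB(OC)OC (their atoms stay only in 11 and 12)
Why: Cooperative directed ortho-metalation at the carbon flanked by both alkoxy groups (faster than benzylic deprotonation at 0 °C), then borylation/oxidation, installs the central oxygen of ring B.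

Step 6
Reactants: 13 2-(benzyloxy)-6-methoxyphenol
Product: 15 1,2-bis(benzyloxy)-5-iodo-3-methoxybenzene, via 2-(benzyloxy)-4-iodo-6-methoxyphenol 14 (not isolated)
Conditions: I2 (1.0 equiv), K2CO3 (2.5 equiv), DMF, 0 °C → rt; then BnBr (1.3 equiv), 60 °C
Reagents that add atoms: iodine II; benzyl bromide BrCc1ccccc1
Why: With both ortho positions blocked, electrophilic iodination of the phenoxide can only go para, and Williamson O-benzylation follows in the same pot.

Step 7
Reactants: 15 1,2-bis(benzyloxy)-5-iodo-3-methoxybenzene; 16 3-oxocyclobutane-1-carboxylic acid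
Product: 17 3-[3,4-bis(benzyloxy)-5-methoxyphenyl]cyclobutan-1-one
Conditions: 16 (1.5 equiv), Ir[dF(CF3)ppy]2(dtbbpy)PF6 (1 mol%), NiCl2·glyme (10 mol%), dtbbpy (15 mol%), Cs2CO3 (1.5 equiv), DMF, blue LEDs, rt
Reagents that add atoms: none
Why: Metallaphotoredox decarboxylative arylation: the photocatalyst oxidises the caesium carboxylate, loss of CO2 gives the 3-oxocyclobutyl radical, and nickel (after oxidative addition of 15) captures it and reductively eliminates the C(sp3)–C(sp2) bond; 17 is achiral.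

Step 8
Reactants: 17 3-[3,4-bis(benzyloxy)-5-methoxyphenyl]cyclobutan-1-one; 8 3-[4-(benzyloxy)-3-methoxyphenyl]propanal
Product: 19 (2S,6S)-2-[3,4-bis(benzyloxy)-5-methoxyphenyl]-6-{2-[4-(benzyloxy)-3-methoxyphenyl]ethyl}oxan-4-one, via ring-opened enol cation 18 (not isolated)
Conditions: 8 (1.5 equiv), chiral IDPi Brønsted acid (BINOL-derived imidodiphosphorimidate, 3,3′-aryl = 3,5-(CF3)2C6H3, N–SO2CF3; 5 mol%), 4 Å MS, toluene, −40 °C
Reagents that add atoms: none
Why: Proposed new method: the confined chiral acid protonates the strained ketone of 17, whose C2–C3 bond (about 26 kcal/mol of ring strain) ionises with push from the para-benzyloxyaryl group to the enol/benzylic cation 18, held as an ion pair with the chiral anion; the aldehyde oxygen of 8 adds to the benzylic carbon to give an oxocarbenium ion, and the enol carbon closes onto it through a chair transition state (stepwise and ionic; this C–C bond formation inside the anion pocket sets C6, and the reversible benzylic C–O bond settles C2 in the diequatorial 2,6-cis chair), releasing the 4-ketone and the acid; the closest known reaction types are the Lewis-acid-catalysed formal (4+2) ring expansion of 3-alkoxycyclobutanones with aldehydes, the Sc(OTf)3-catalysed annulation of aryl donor–acceptor cyclobutanes with aldehydes to cis-2,6-tetrahydropyrans, and confined-acid-catalysed asymmetric Prins cyclisations of aliphatic aldehydes, none of which covers an aryl-donor cyclobutanone or an enantioselective version.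

Step 9
Reactants: 19 (2S,6S)-2-[3,4-bis(benzyloxy)-5-methoxyphenyl]-6-{2-[4-(benzyloxy)-3-methoxyphenyl]ethyl}oxan-4-one
Product: 21 (2S,4S,6S)-2-[3,4-bis(benzyloxy)-5-methoxyphenyl]-6-{2-[4-(benzyloxy)-3-methoxyphenyl]ethyl}oxan-4-yl acetate, via lithium oxan-4-olate 20 (not isolated)
Conditions: LiBH(s-Bu)3 (1.2 equiv), THF, −78 °C; then Ac2O (3 equiv), DMAP (0.2 equiv), −78 °C → rt
Reagents that add atoms: acetic anhydride CC(=O)OC(C)=O; LiBH(s-Bu)3 [Li+].CCC(C)[BH-](C(C)CC)C(C)CC (its lithium stays only in 20)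
Why: Stereoselective ketone reduction by a bulky hydride, which attacks the chair ketone equatorially to give the axial (4S) alkoxide trans to the two equatorial substituents, followed by O-acylation in the same pot.

Step 10
Reactants: 21 (2S,4S,6S)-2-[3,4-bis(benzyloxy)-5-methoxyphenyl]-6-{2-[4-(benzyloxy)-3-methoxyphenyl]ethyl}oxan-4-yl acetate
Product: 22 (2S,4S,6S)-2-(3,4-dihydroxy-5-methoxyphenyl)-6-[2-(4-hydroxy-3-methoxyphenyl)ethyl]oxan-4-yl acetate
Conditions: H2 (1 atm), 10% Pd/C, EtOAc, rt
Reagents that add atoms: none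
Why: Catalytic hydrogenolysis cleaves the three aryl benzyl ethers much faster than the cyclic benzylic C2–O bond (neutral solvent, stopped at full conversion), leaving the acetate and all three stereocentres untouched.

**Compound list**
1 | anisole | COc1ccccc1 | starting material
2 | (2-methoxyphenyl)lithium | COc1ccccc1[Li] | intermediate
3 | lithium trimethoxy(2-methoxyphenyl)borate | [Li+].CO[B-](OC)(OC)c1ccccc1OC | intermediate
4 | 2-methoxyphenol | COc1ccccc1O | intermediate
5 | 4-iodo-2-methoxyphenol | COc1cc(I)ccc1O | intermediate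
6 | 1-(benzyloxy)-4-iodo-2-methoxybenzene | COc1cc(I)ccc1OCc1ccccc1 | intermediate
7 | prop-2-en-1-ol (allyl alcohol) | OCC=C | starting material
8 | 3-[4-(benzyloxy)-3-methoxyphenyl]propanal | COc1cc(CCC=O)ccc1OCc1ccccc1 | intermediate
9 | 3-(benzyloxy)phenol | Oc1cccc(OCc2ccccc2)c1 | starting material
10 | 1-(benzyloxy)-3-methoxybenzene | COc1cccc(OCc2ccccc2)c1 | intermediate
11 | [2-(benzyloxy)-6-methoxyphenyl]lithium | COc1cccc(OCc2ccccc2)c1[Li] | intermediate
12 | lithium [2-(benzyloxy)-6-methoxyphenyl]trimethoxyborate | [Li+].CO[B-](OC)(OC)c1c(OC)cccc1OCc1ccccc1 | intermediate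
13 | 2-(benzyloxy)-6-methoxyphenol | COc1cccc(OCc2ccccc2)c1O | intermediate
14 | 2-(benzyloxy)-4-iodo-6-methoxyphenol | COc1cc(I)cc(OCc2ccccc2)c1O | intermediate
15 | 1,2-bis(benzyloxy)-5-iodo-3-methoxybenzene | COc1cc(I)cc(OCc2ccccc2)c1OCc1ccccc1 | intermediate
16 | 3-oxocyclobutane-1-carboxylic acid | OC(=O)C1CC(=O)C1 | starting material
17 | 3-[3,4-bis(benzyloxy)-5-methoxyphenyl]cyclobutan-1-one | COc1cc(C2CC(=O)C2)cc(OCc2ccccc2)c1OCc1ccccc1 | intermediate
18 | 4-[3,4-bis(benzyloxy)-5-methoxyphenyl]-2-hydroxybut-1-en-4-ylium (ring-opened enol cation, ion-paired with the catalyst anion) | C=C(O)C[CH+]c1cc(OC)c(OCc2ccccc2)c(OCc2ccccc2)c1 | intermediate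
19 | (2S,6S)-2-[3,4-bis(benzyloxy)-5-methoxyphenyl]-6-{2-[4-(benzyloxy)-3-methoxyphenyl]ethyl}oxan-4-one | COc1cc(CC[C@H]2CC(=O)C[C@@H](c3cc(OCc4ccccc4)c(OCc4ccccc4)c(OC)c3)O2)ccc1OCc1ccccc1 | intermediate
20 | lithium (2S,4S,6S)-2-[3,4-bis(benzyloxy)-5-methoxyphenyl]-6-{2-[4-(benzyloxy)-3-methoxyphenyl]ethyl}oxan-4-olate | [Li+].COc1cc(CC[C@H]2C[C@H]([O-])C[C@@H](c3cc(OCc4ccccc4)c(OCc4ccccc4)c(OC)c3)O2)ccc1OCc1ccccc1 | intermediate
21 | (2S,4S,6S)-2-[3,4-bis(benzyloxy)-5-methoxyphenyl]-6-{2-[4-(benzyloxy)-3-methoxyphenyl]ethyl}oxan-4-yl acetate | COc1cc(CC[C@H]2C[C@H](OC(C)=O)C[C@@H](c3cc(OCc4ccccc4)c(OCc4ccccc4)c(OC)c3)O2)ccc1OCc1ccccc1 | intermediate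
22 | (2S,4S,6S)-2-(3,4-dihydroxy-5-methoxyphenyl)-6-[2-(4-hydroxy-3-methoxyphenyl)ethyl]oxan-4-yl acetate (CNP0143286.2) | COc1cc(CC[C@H]2C[C@H](OC(C)=O)C[C@@H](c3cc(O)c(O)c(OC)c3)O2)ccc1O | target

**Step count and risks**
Total step count: 10. Longest linear sequence: 7 steps (9 → 10 → 13 → 15 → 17 → 19 → 21 → 22).

Three steps most likely to fail:

Step 7 (decarboxylative arylation). The electron-rich aryl iodide and the small-ring secondary radical may couple in low yield. The fallback sets out from 15 and comes back at 17. Suzuki–Miyaura vinylation of 15 (potassium vinyltrifluoroborate, PdCl2(dppf), K2CO3, THF/H2O, 70 °C) gives 1,2-bis(benzyloxy)-5-ethenyl-3-methoxybenzene F1. Addition of dichloroketene (Cl3CCOCl, Zn–Cu couple, Et2O, rt) gives racemic 3-[3,4-bis(benzyloxy)-5-methoxyphenyl]-2,2-dichlorocyclobutan-1-one F2. Zn dust in AcOH at rt removes both chlorines and returns 17.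

Step 8 (the proposed ring expansion). The cyclobutanone may fail to ionise, cation 18 may isomerise to the open-chain enone, ring A may intercept a cation, or the ee may be low. The fallback uses known chemistry, sets out from 15 and 8, and comes back at 19. Heck reaction of 15 with methyl vinyl ketone (Pd(OAc)2, n-Bu4NCl, NaHCO3, DMF, 60 °C) gives (3E)-4-[3,4-bis(benzyloxy)-5-methoxyphenyl]but-3-en-2-one F3. Its boron enolate (the antipode of Ipc2BCl that gives the 5S alcohol, Et3N, Et2O, −78 °C) adds to 8 to give (1E,5S)-1-[3,4-bis(benzyloxy)-5-methoxyphenyl]-7-[4-(benzyloxy)-3-methoxyphenyl]-5-hydroxyhept-1-en-3-one F4. Acid-mediated 6-endo oxa-Michael cyclisation (Amberlyst-15, CH2Cl2, rt, thermodynamic control) closes the 2,6-cis ketone 19; the moderate ee typical of this aldol would be upgraded by recrystallising 19.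

Step 9 (one-pot reduction/acetylation). The borane-complexed axial alkoxide may acetylate sluggishly, or the reduction may be less selective than expected. The fallback sets out from 19 and comes back at 21. NaBH4 (MeOH, −20 °C, axial attack) gives the equatorial alcohol (2S,4R,6S)-2-[3,4-bis(benzyloxy)-5-methoxyphenyl]-6-{2-[4-(benzyloxy)-3-methoxyphenyl]ethyl}oxan-4-ol F5. Mitsunobu inversion with acetic acid (PPh3, DIAD, AcOH, THF, 0 °C → rt) gives the axial acetate 21 directly.

**Further compounds**
F1 | step 7 | 1,2-bis(benzyloxy)-5-ethenyl-3-methoxybenzene | COc1cc(C=C)cc(OCc2ccccc2)c1OCc1ccccc1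
F2 | step 7 | 3-[3,4-bis(benzyloxy)-5-methoxyphenyl]-2,2-dichlorocyclobutan-1-one (racemic) | COc1cc(C2CC(=O)C2(Cl)Cl)cc(OCc2ccccc2)c1OCc1ccccc1
F3 | step 8 | (3E)-4-[3,4-bis(benzyloxy)-5-methoxyphenyl]but-3-en-2-one | COc1cc(/C=C/C(C)=O)cc(OCc2ccccc2)c1OCc1ccccc1
F4 | step 8 | (1E,5S)-1-[3,4-bis(benzyloxy)-5-methoxyphenyl]-7-[4-(benzyloxy)-3-methoxyphenyl]-5-hydroxyhept-1-en-3-one | COc1cc(CC[C@H](O)CC(=O)/C=C/c2cc(OCc3ccccc3)c(OCc3ccccc3)c(OC)c2)ccc1OCc1ccccc1
F5 | step 9 | (2S,4R,6S)-2-[3,4-bis(benzyloxy)-5-methoxyphenyl]-6-{2-[4-(benzyloxy)-3-methoxyphenyl]ethyl}oxan-4-ol | COc1cc(CC[C@H]2C[C@@H](O)C[C@@H](c3cc(OCc4ccccc4)c(OCc4ccccc4)c(OC)c3)O2)ccc1OCc1ccccc1
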